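**Retrosynthetic overview**
1. Target 5 ⇐ 4 by cleavage of one aryl silyl ether.
2. 4 ⇐ diaryl ether C–O bond: the free OH of phenol 2 (ring B) adds to the C-3–H position of 2,6-dibromo-1,4-benzoquinone 1 (ring A) by oxa-Michael addition and aromatisation.
3. 2 ⇐ 1 by conjugate bromosilylation, which adds the third bromine and tells the two oxygens apart in one operation.
4. No ring is built. Both six-membered rings come from the same quinone 1; ring B is elaborated first and ring A is attached second.

Assumption: the target has no stereocentre and no configurationally stable axis, so it is made as the single achiral compound; 1 is taken as purchased (it is also one oxidation step from 2,4,6-tribromophenol).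

**Step 1**
Reactants: 1 2,6-dibromo-1,4-benzoquinone
Product: 2 2,3,5-tribromo-4-[(triisopropylsilyl)oxy]phenol
Conditions: TIPSOTf (1.1 equiv), n-Bu4NBr (1.2 equiv), MeCN, −20 °C; then 1, −20 °C → rt, Ar
Reagents that add atoms: triisopropylsilyl trifluoromethanesulfonate (TIPSOTf), CC(C)[Si](OS(=O)(=O)C(F)(F)F)(C(C)C)C(C)C; tetrabutylammonium bromide, CCCC[N+](CCCC)(CCCC)CCCC.[Br-]
Why: Conjugate bromosilylation of a quinone (1,4-addition of a silyl bromide, a known reaction type of halosilanes with benzoquinones): bromide adds productively only at the C–H carbon β to the bromine-flanked carbonyl, that enolate oxygen is silylated, and aromatisation moves the C-3 proton to the other oxygen, so the TIPS group sits between two bromines and the free OH lies next to the new bromine; no stereocentre is formed.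

**Step 2**
Reactants: 2 2,3,5-tribromo-4-[(triisopropylsilyl)oxy]phenol; 1 2,6-dibromo-1,4-benzoquinone (2.3 equiv)
Product: 4 3,5-dibromo-2-[2,3,5-tribromo-4-(triisopropylsilyloxy)phenoxy]benzene-1,4-diol, via aryloxyquinone 3 (not isolated)
Conditions: CsOPiv (20 mol%), 4 Å MS, MeCN, 0 °C → rt, dark, Ar; then aq. Na2S2O4, EtOAc, rt
Reagents that add atoms: none
Why: Proposed new method: a carboxylate-relay dehydrogenative oxa-Michael addition (C–H aryloxylation) of a 2,6-dihaloquinone — pivalate reversibly deprotonates the acidic phenol 2 (pKa about 7), the phenoxide adds reversibly to C-3 of 1 (the C–H β-carbon of the bromine-flanked carbonyl, giving an α-bromo-stabilised enolate), and pivalic acid relays the C-3 proton to oxygen so that aromatisation makes the addition irreversible and gives 4 directly; the second equivalent of 1 dehydrogenates 4 to 3 (the aryloxy group lowers the quinone potential) and the dithionite work-up returns all material to 4; 2 cannot enter quinone/hydroquinone exchange because one of its oxygens is silylated, ipso attack at C–Br is disfavoured by the ortho-bromo bulk of the nucleophile, and no stereocentre is formed; the closest known reaction types are thia- and aza-Michael addition/re-oxidation of quinones and the addition of hydroxide to C-3 of 2,6-dihalobenzoquinones, whereas a hindered polyhalophenol has not been added to a haloquinone C–H position in this way.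

**Step 3**
Reactants: 4 3,5-dibromo-2-[2,3,5-tribromo-4-(triisopropylsilyloxy)phenoxy]benzene-1,4-diol
Product: 5 3,5-dibromo-2-(2,3,5-tribromo-4-hydroxyphenoxy)benzene-1,4-diol
Conditions: KHF2 (2.5 equiv), MeOH, rt, Ar
Reagents that add atoms: none
Why: Fluoride-mediated cleavage of an aryl silyl ether, driven by the Si–F bond and the good 2,6-dibromophenoxide leaving group; the mildly acidic medium keeps the bromohydroquinone from air oxidation and leaves the diaryl ether and the C–Br bonds untouched, and no stereocentre is involved.

**Compound list**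
1 | 2,6-dibromo-1,4-benzoquinone | O=C1C=C(Br)C(=O)C(Br)=C1 | starting material
2 | 2,3,5-tribromo-4-[(triisopropylsilyl)oxy]phenol | CC(C)[Si](Oc1c(Br)cc(O)c(Br)c1Br)(C(C)C)C(C)C | intermediate
3 | 3,5-dibromo-2-[2,3,5-tribromo-4-(triisopropylsilyloxy)phenoxy]cyclohexa-2,5-diene-1,4-dione (aryloxyquinone) | CC(C)[Si](Oc1c(Br)cc(OC2=C(Br)C(=O)C(Br)=CC2=O)c(Br)c1Br)(C(C)C)C(C)C | intermediate
4 | 3,5-dibromo-2-[2,3,5-tribromo-4-(triisopropylsilyloxy)phenoxy]benzene-1,4-diol | CC(C)[Si](Oc1c(Br)cc(Oc2c(Br)c(O)c(Br)cc2O)c(Br)c1Br)(C(C)C)C(C)C | intermediate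
5 | 3,5-dibromo-2-(2,3,5-tribromo-4-hydroxyphenoxy)benzene-1,4-diol (achiral) | Oc1cc(Br)c(O)c(Br)c1Oc1cc(Br)c(O)c(Br)c1Br | target

**Total step count:** 3. **Longest linear sequence:** 3 steps (1 → 2 → 4 → 5).

**Steps most likely to fail and their fallbacks**

Step 2 (the proposed new step). The phenoxide may attack a C–Br carbon of 1 and displace bromide instead of adding at C-3–H, or the liberated 2,6-dibromohydroquinone may compete as a nucleophile. The fallback uses known diaryliodonium O-arylation; it sets out from 2 and comes back to the route at 4. The partner is made from 1: reduction with aqueous Na2S2O4 gives 2,6-dibromobenzene-1,4-diol F1, MeI/K2CO3 in acetone gives 1,3-dibromo-2,5-dimethoxybenzene F6, and NIS/TFA in MeCN iodinates the only type of free position to give 1,3-dibromo-4-iodo-2,5-dimethoxybenzene F7. Oxidation with mCPBA/TsOH·H2O followed by 1,3,5-trimethoxybenzene gives (2,4-dibromo-3,6-dimethoxyphenyl)(2,4,6-trimethoxyphenyl)iodonium tosylate F8. Phenol 2 with K2CO3 in MeCN at 50 °C takes the hindered, non-trimethoxyphenyl aryl group metal-free, leaving all C–Br bonds intact, to give 1,3-dibromo-2,5-dimethoxy-4-[2,3,5-tribromo-4-(triisopropylsilyloxy)phenoxy]benzene F9. BBr3 in CH2Cl2 (−78 → 0 °C) cleaves both methyl ethers to give 4; any material that has also lost the silyl group is already 5.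

Step 1. If the bromide adduct shuffles its proton before silylation, the TIPS group can end up on the less hindered oxygen and give the wrong regioisomer. The fallback fixes the regiochemistry by acidity-controlled protection and electrophilic bromination; it sets out from 1 and comes back to the route at 5. Reduction of 1 with aqueous Na2S2O4 gives 2,6-dibromobenzene-1,4-diol F1. MOMCl with 1.0 equiv K2CO3 in acetone at 0 °C alkylates the much more acidic OH between the bromines (pKa about 6.7 against about 10) to give 3,5-dibromo-4-(methoxymethoxy)phenol F2. NBS (1.0 equiv, MeCN, −20 °C) brominates once ortho to the free OH to give 2,3,5-tribromo-4-(methoxymethoxy)phenol F3. Coupling of F3 with 1 under the step 2 conditions passes through 3,5-dibromo-2-[2,3,5-tribromo-4-(methoxymethoxy)phenoxy]cyclohexa-2,5-diene-1,4-dione F4 and gives, after the dithionite work-up, 3,5-dibromo-2-[2,3,5-tribromo-4-(methoxymethoxy)phenoxy]benzene-1,4-diol F5. HCl in MeOH at 40 °C removes the MOM group to give 5.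

Step 3. The TIPS group between two ortho bromines may be slow to cleave, and the free pentabromo triphenol may oxidise or degrade while fluoride is present. The fallback removes the silyl group at the oxidation-insensitive quinone stage and makes a neutral reduction the last operation; it sets out from 3 (isolated by chromatography when the dithionite work-up of step 2 is left out) and comes back to the route at 5. Et3N·3HF in MeCN at 0 °C → rt gives 3,5-dibromo-2-(2,3,5-tribromo-4-hydroxyphenoxy)cyclohexa-2,5-diene-1,4-dione F10, which is reduced without storage by ascorbic acid in THF/H2O at rt to 5.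

**Further compounds**
F1 | step 1 | 2,6-dibromobenzene-1,4-diol | Oc1cc(Br)c(O)c(Br)c1
F2 | step 1 | 3,5-dibromo-4-(methoxymethoxy)phenol | COCOc1c(Br)cc(O)cc1Br
F3 | step 1 | 2,3,5-tribromo-4-(methoxymethoxy)phenol | COCOc1c(Br)cc(O)c(Br)c1Br
F4 | step 1 | 3,5-dibromo-2-[2,3,5-tribromo-4-(methoxymethoxy)phenoxy]cyclohexa-2,5-diene-1,4-dione | COCOc1c(Br)cc(OC2=C(Br)C(=O)C(Br)=CC2=O)c(Br)c1Br
F5 | step 1 | 3,5-dibromo-2-[2,3,5-tribromo-4-(methoxymethoxy)phenoxy]benzene-1,4-diol | COCOc1c(Br)cc(Oc2c(Br)c(O)c(Br)cc2O)c(Br)c1Br
F6 | step 2 | 1,3-dibromo-2,5-dimethoxybenzene | COc1cc(Br)c(OC)c(Br)c1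
F7 | step 2 | 1,3-dibromo-4-iodo-2,5-dimethoxybenzene | COc1cc(Br)c(OC)c(Br)c1I
F8 | step 2 | (2,4-dibromo-3,6-dimethoxyphenyl)(2,4,6-trimethoxyphenyl)iodonium p-toluenesulfonate | COc1cc(OC)c([I+]c2c(OC)cc(Br)c(OC)c2Br)c(OC)c1.Cc1ccc(cc1)S(=O)(=O)[O-]
F9 | step 2 | 1,3-dibromo-2,5-dimethoxy-4-[2,3,5-tribromo-4-(triisopropylsilyloxy)phenoxy]benzene | COc1cc(Br)c(OC)c(Br)c1Oc1cc(Br)c(O[Si](C(C)C)(C(C)C)C(C)C)c(Br)c1Br
F10 | step 3 | 3,5-dibromo-2-(2,3,5-tribromo-4-hydroxyphenoxy)cyclohexa-2,5-diene-1,4-dione | O=C1C=C(Br)C(=O)C(Br)=C1Oc1cc(Br)c(O)c(Br)c1Br
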